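The numbers in the tables were computed with made-up constants, and the scatter is random.

- The constants I wanted were two: a frozen rate v, the early rate of product formation held flat through a run, and k, the first-order constant for partner lost by itself.

| flask | starting material | partner | catalyst | time |
|---|---|---|---|---|
| alpha | 120 mM | 120 mM | 6.00 mM |  |
| gamma | 48.0 mM | 48.0 mM | 6.00 mM |  |
| delta | 180 mM | 120 mM | 6.00 mM |  |
| theta | 120 mM | 120 mM | 18.0 mM |  |
| zeta | 290 mM | 120 mM | 6.00 mM | 140 s |

- alpha run (time / s: [product] / mM): 11: 10.3; 32: 30.5; 62: 57.7; 98: 85.9; 140: 101.8
- gamma run (time / s: [product] / mM): 11: 9.0; 32: 24.3; 62: 38.0; 98: 42.8; 140: 43.8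
- delta run (time / s: [product] / mM): 11: 10.5; 32: 30.0; 62: 58.2; 98: 86.5; 140: 102.5
- theta run (time / s: [product] / mM): 11: 30.4; 32: 84.2; 62: 111.4; 98: 114.2; 140: 114.0

(standard deviation of a reading: 0.4 mM)

- reaction order in [partner] at the outset, round the charge of the alpha run, defined at two percent of the starting material turned into product
- reaction order in [starting material] at the outset, round the charge of the alpha run, defined at two percent of the starting material turned into product (one fixed amount of product, the same in the runs compared)
- product in the zeta run at 140 s, as a share of the starting material charged
- which of these the readings show (nothing beyond the main steps / the catalyst wakes slowly / the second partner is lost by itself / the substrate is lost by itself / the catalyst dies in pairs / the product binds the substrate)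

- Overall: starting material + partner -> product, with catalyst as catalyst.
- Constant volume, constant temperature.
- Bound and free are read together.
- "The second partner" is partner.
- An order is taken over about fifteen percent of the charge, up and down.

- Freezing v looked fair: over the first 11 s the alpha and delta runs made product at 0.936 mM s⁻¹ and 0.955 mM s⁻¹, and the gamma run, with 48.0 mM of partner against 120 mM, still made it at 0.818 mM s⁻¹.
- The theta run, with 18.0 mM of catalyst against 6.00 mM, made product at 2.76 mM s⁻¹ over its first 11 s, which is 2.95 times the figure for the alpha run.
- The theta run flattened at 114.0 mM from 120 mM of each reactant, a shortfall of 6.00 mM.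
- The delta run held 60.0 mM more starting material and read 102.5 mM against 101.8 mM for the alpha run, so I booked the shortfall to the partner.
- At a flat rate, partner falls roughly in a straight line from its charge R, so its mean is R/2, over a time P/v for a final product P. The loss is then k(R/2)(P/v).
- Putting the theta numbers in gave the leak constant k = 0.00242 s⁻¹.
- The same line gives a leak ratio, partner lost per product made, of kR/(2v), and a ceiling on product of R divided by one plus that ratio.
- For the zeta run the partner is the limiting reagent, 120 mM against 290 mM of starting material. Taking the alpha rate for it, the leak ratio came to 0.155, the ceiling to 103.9 mM, and the share to 35.8%.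
- The weak link was the frozen rate. Between 98 s and 140 s the delta run made product at 0.381 mM s⁻¹, slower than v, and at 140 s it stood at 102.5 mM, below my ceiling.
- I therefore reforged the estimate on that reading, which gave 35.3% for the zeta run.
- The forecast gave 35.4%, with orders of 0.1 in partner and 0.01 in starting material, and the verdict: the second partner is lost by itself. Its ground was “Zeta should therefore follow delta”, and its leak constant was about 0.002 per second where mine was 0.00242 s⁻¹.

- The zeta run gave 35.4% at 140 s, which is 102.8 mM of product, with orders of 0.062 in partner and 0.0051 in starting material; the readings show this: the second partner is lost by itself.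

    catalyst + starting material ⇌ catalyst-substrate complex, settled at all times (100.0 M⁻¹)
    catalyst-substrate complex + partner ⇌ ternary complex, settled at all times (160.0 M⁻¹)
    ternary complex → product + catalyst (0.1690 s⁻¹)
    partner → lost reagent (0.002620 s⁻¹)

- A fit with the starting material lost by itself left a root mean square residual of 3.9 in units of the scatter. The ceiling of 104 mM stood 1.20 mM above the zeta product. In the gamma run, k with 0.85 mM s⁻¹ gives a leak ratio of 0.0685 and a ceiling of 44.9 mM, and the reading at 140 s was 43.8 mM.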